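**Plan**
- Retrosynthesis: the acid is traced back to its methyl ester. With the furan numbered O1, C2 (CH2CO2H), C3, C4, C5 (hexadecyl), the O1–C2 bond and the CH2–C(=O) bond are then cut together, which leads to (Z)-henicos-3-en-1-yn-5-ol, CO and methanol.
- Enabling feature: the furan-2-acetic unit is the aromatic tautomer of a 2-(alkoxycarbonylmethylene)-2,5-dihydrofuran that still has a hydrogen on C5, so the ring oxygen and the carboxyl carbon can be attached to the two carbons of one terminal alkyne.
- The enynol is cut at its alkene–alkyne (sp2–sp) bond (Sonogashira coupling) and at the carbinol–alkyne bond of nonadec-1-yn-3-ol (Grignard addition to heptadecanal).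
- Forward: the C21 chain is assembled first (C17 + C2, iodination, cis reduction, + C2); the only ring, the furan, closes in step 6; ester hydrolysis ends the route.
- Stereochemistry: the target has no stereocentre. The Z-alkene needed for ring closure comes from syn hydrogen delivery by diimide and is retained in the coupling.

Key step: step 6

Remark: compounds 3 to 9 and 12 are carried as racemates at the carbinol carbon; no control is needed because this carbon ends as the sp2 furan carbon C5.

**Step 1**
Reactants: 1 heptadecanal; 2 ethynylmagnesium bromide
Product: 4 racemic nonadec-1-yn-3-ol, via bromomagnesium nonadec-1-yn-3-olate 3 (not isolated)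
Conditions: THF, 0 °C to rt; then 1 M aq. HCl, 0 °C
Reagents that add atoms: none
Why: Grignard 1,2-addition of an alkynylmagnesium halide to an unhindered aliphatic aldehyde is fast at 0 °C and creates the carbinol centre without facial bias, so 4 forms as the racemate, which is harmless because this carbon later becomes furan C5.

**Step 2**
Reactants: 4 racemic nonadec-1-yn-3-ol
Product: 5 racemic 1-iodononadec-1-yn-3-ol
Conditions: NIS, AgNO3 (cat.), acetone, rt, dark
Reagents that add atoms: N-iodosuccinimide, O=C1CCC(=O)N1I
Why: Silver-catalysed electrophilic iodination of a terminal alkyne (a silver acetylide intercepted by NIS) is selective for the sp C–H bond and tolerates the free secondary propargylic alcohol.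

**Step 3**
Reactants: 5 racemic 1-iodononadec-1-yn-3-ol
Product: 6 racemic (Z)-1-iodononadec-1-en-3-ol
Conditions: NBSH (2-nitrobenzenesulfonylhydrazide), Et3N, THF/i-PrOH, rt
Reagents that add atoms: none
Why: Diimide cis-semireduction of a 1-iodoalkyne: diimide released from NBSH by Et3N transfers two hydrogens to the same face of the triple bond in a concerted six-centre step, which fixes the Z geometry without touching the C–I bond or the alcohol, and the haloalkene product is reduced far more slowly than the iodoalkyne.

**Step 4**
Reactants: 6 racemic (Z)-1-iodononadec-1-en-3-ol; 7 trimethylsilylacetylene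
Product: 8 racemic (Z)-1-(trimethylsilyl)henicos-3-en-1-yn-5-ol
Conditions: Pd(PPh3)2Cl2 (cat.), CuI (cat.), Et3N, THF, rt, degassed
Reagents that add atoms: none
Why: Sonogashira coupling: the alkenyl C–I bond adds to zerovalent palladium with retention, the copper acetylide of 7 transmetalates and reductive elimination forms the sp2–sp bond, so the Z geometry is carried over, the free allylic alcohol is tolerated at room temperature and the silyl cap keeps the enynol from cyclising in the presence of the copper and palladium salts.

**Step 5**
Reactants: 8 racemic (Z)-1-(trimethylsilyl)henicos-3-en-1-yn-5-ol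
Product: 9 racemic (Z)-henicos-3-en-1-yn-5-ol
Conditions: K2CO3 (cat.), MeOH, 0 °C to rt
Reagents that add atoms: none
Why: Base-catalysed methanolysis of the alkynyl C–Si bond (protodesilylation) is fast at or below room temperature with catalytic K2CO3, conditions too mild to isomerise the Z-alkene or to drive the hydroxyl onto the alkyne.

**Step 6**
Reactants: 9 racemic (Z)-henicos-3-en-1-yn-5-ol; 10 carbon monoxide; 11 methanol
Product: 13 methyl 2-(5-hexadecylfuran-2-yl)acetate, via methyl (E)-2-(5-hexadecylfuran-2(5H)-ylidene)acetate 12 (not isolated)
Conditions: PdI2 (1 mol %), KI (10 mol %), CO/air 9:1 (ca. 100 atm), MeOH, 65 °C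
Reagents that add atoms: none
Why: [PdI4]2−, formed from PdI2 and KI, binds the terminal alkyne of 9, and the hydroxyl oxygen attacks the internal alkyne carbon anti to the metal, closing the furan ring in the 5-exo-dig mode (O1–C2) and leaving a vinyl complex of divalent palladium at the former terminal carbon. CO inserts into this Pd–C bond and methanol cleaves the acylpalladium to the E-configured exocyclic ester 12, releasing HI and zerovalent palladium, which O2 and HI return to PdI2 with water as the only coproduct. Intermediate 12 then moves the hydrogen of C5 to the exocyclic carbon and becomes the aromatic furan-2-acetate 13; no stereocentre is created and the racemic carbinol centre is erased. The closest known reaction type is the PdI2/KI-catalysed oxidative cyclisation–alkoxycarbonylation of (Z)-2-en-4-yn-1-ols with a terminal triple bond to furan-2-acetic esters. The step needs carbonylative 5-exo-dig closure to win over 6-endo-dig attack and over protonolysis of the vinylpalladium, which would give the 2-methylfuran. The Z-alkene holds the hydroxyl within reach of the internal alkyne carbon, the unsubstituted terminal carbon accepts CO, and high CO pressure with excess iodide favours insertion over protonolysis.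

**Step 7**
Reactants: 13 methyl 2-(5-hexadecylfuran-2-yl)acetate
Product: 15 2-(5-hexadecylfuran-2-yl)acetic acid, via lithium 2-(5-hexadecylfuran-2-yl)acetate 14 (not isolated)
Conditions: LiOH·H2O, THF/H2O, 0 °C to rt, argon; then 1 M aq. HCl to pH 3, 0 °C
Reagents that add atoms: lithium hydroxide, [Li+].[OH-]
Why: Saponification by acyl–oxygen cleavage of an unhindered methyl ester proceeds in the cold, the hydroxide oxygen ending up in the carboxyl group, and brief acidification at 0 °C with immediate extraction frees the acid without exposing the acid-sensitive 2,5-dialkylfuran to strong acid or the arylacetic-type acid to heat.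

**Compound list**
1 | heptadecanal | CCCCCCCCCCCCCCCCC=O | starting material
2 | ethynylmagnesium bromide | C#C[Mg]Br | starting material
3 | bromomagnesium nonadec-1-yn-3-olate (racemic) | C#CC(O[Mg]Br)CCCCCCCCCCCCCCCC | intermediate
4 | nonadec-1-yn-3-ol (racemic) | C#CC(O)CCCCCCCCCCCCCCCC | intermediate
5 | 1-iodononadec-1-yn-3-ol (racemic) | IC#CC(O)CCCCCCCCCCCCCCCC | intermediate
6 | (Z)-1-iodononadec-1-en-3-ol (racemic) | I/C=C\C(O)CCCCCCCCCCCCCCCC | intermediate
7 | trimethylsilylacetylene | C#C[Si](C)(C)C | starting material
8 | (Z)-1-(trimethylsilyl)henicos-3-en-1-yn-5-ol (racemic) | C[Si](C)(C)C#C/C=C\C(O)CCCCCCCCCCCCCCCC | intermediate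
9 | (Z)-henicos-3-en-1-yn-5-ol (racemic) | C#C/C=C\C(O)CCCCCCCCCCCCCCCC | intermediate
10 | carbon monoxide | [C-]#[O+] | starting material
11 | methanol | CO | starting material
12 | methyl (E)-2-(5-hexadecylfuran-2(5H)-ylidene)acetate (racemic) | COC(=O)/C=C1/OC(CCCCCCCCCCCCCCCC)C=C1 | intermediate
13 | methyl 2-(5-hexadecylfuran-2-yl)acetate | CCCCCCCCCCCCCCCCc1ccc(CC(=O)OC)o1 | intermediate
14 | lithium 2-(5-hexadecylfuran-2-yl)acetate | CCCCCCCCCCCCCCCCc1ccc(CC(=O)[O-])o1.[Li+] | intermediate
15 | 2-(5-hexadecylfuran-2-yl)acetic acid | CCCCCCCCCCCCCCCCc1ccc(CC(=O)O)o1 | target

**Step count**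
Total steps: 7. Longest linear sequence: 7 steps (1 to 15).

**Steps most likely to fail**

Step 6. The vinylpalladium intermediate may be protonated before CO inserts, which gives non-carbonylative cycloisomerisation. The catalyst may also stall through deposition of palladium metal if reoxidation lags with the poorly methanol-soluble lipid substrate. The fallback sets out from 6 and returns at 13, bringing the ester carbon in with the alkyne and closing the ring by a polar addition. Iodoalkene 6 would be coupled with methyl propiolate under amine-free Sonogashira conditions (Pd(PPh3)2Cl2, CuI, K2CO3, THF) to give methyl (Z)-6-hydroxydocos-4-en-2-ynoate F1. Catalytic DBU in THF would then let the hydroxyl add to the β-carbon of the ynoate in a 5-exo-dig oxa-Michael closure. This gives the exocyclic dihydrofuran 12 or its geometric isomer methyl (Z)-2-(5-hexadecylfuran-2(5H)-ylidene)acetate F2, both of which aromatise to 13.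

Step 3. Over-reduction of the iodoalkene and incomplete consumption of the iodoalkyne may leave mixtures that resist separation. The fallback sets out from 1 and returns at 8, replacing steps 1 to 4 and setting the Z-alkene by metal reduction of a diyne. Lithium 4-(trimethylsilyl)buta-1,3-diyn-1-ide F3 would be made from 1,4-bis(trimethylsilyl)buta-1,3-diyne and MeLi·LiBr in THF. Its addition to aldehyde 1 at −78 °C, followed by a water quench, would give 1-(trimethylsilyl)henicosa-1,3-diyn-5-ol F4 (racemic). Zinc dust activated with Cu(OAc)2 and AgNO3 in MeOH/H2O should then reduce the triple bond next to the carbinol to the cis-alkene, since the hydroxyl activates it while the silyl-capped triple bond is shielded, and deliver 8.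

Step 5. Basic methanol may trigger ring closure of the unmasked enynol onto its alkyne, and the terminal enyne may oligomerise on concentration. The fallback sets out from 6 and returns at 9, replacing steps 4 and 5 and avoiding both the silyl cap and alkoxide conditions. Ethynylzinc bromide F5, prepared from 2 and ZnBr2 in THF, would be used in excess in a Negishi coupling with 6 (Pd(PPh3)4, THF, 0 °C to rt). This gives 9 directly with retention of the Z geometry, and the crude enynol would be taken into step 6 without storage.

**Further compounds**
F1 | step 6 | methyl (Z)-6-hydroxydocos-4-en-2-ynoate (racemic) | COC(=O)C#C/C=C\C(O)CCCCCCCCCCCCCCCC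
F2 | step 6 | methyl (Z)-2-(5-hexadecylfuran-2(5H)-ylidene)acetate (racemic) | COC(=O)/C=C1\OC(CCCCCCCCCCCCCCCC)C=C1
F3 | step 3 | lithium 4-(trimethylsilyl)buta-1,3-diyn-1-ide | [Li]C#CC#C[Si](C)(C)C
F4 | step 3 | 1-(trimethylsilyl)henicosa-1,3-diyn-5-ol (racemic) | C[Si](C)(C)C#CC#CC(O)CCCCCCCCCCCCCCCC
F5 | step 5 | ethynylzinc bromide | C#C[Zn]Br
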